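**Retrosynthetic overview**
1. Both pyrrole rings are opened at N1–C2. The target comes from an unsymmetrical bis(α‑aryl‑2‑nitrostyrene) by one twofold deoxygenative C–N annulation, which is the last step.
2. The two 1,1‑diarylethene C–C bonds are cut by tosylhydrazone (carbene) cross‑coupling. This gives a para‑dibrominated tetramethoxybenzene and two 2‑nitroacetophenones, the 5‑methoxy one coupled first and the 5‑hydroxy one second, with the phenol left unprotected.
3. The dibromide comes from the tetramethoxyarene by bromination.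
4. Ring order: the central and both outer benzene rings are bought intact; the two pyrrole rings are formed last, together.

Assumption: the target SMILES has no stereodescriptor, the molecule has no stereocentre and the symmetric central ring allows no stereo‑axis, so it is made as the single achiral compound drawn.

**Step 1**
Reactants: 1 1,2,4,5-tetramethoxybenzene
Product: 2 1,4-dibromo-2,3,5,6-tetramethoxybenzene
Conditions: Br2 (2.3 equiv), CH2Cl2, 0 °C to rt; aq. Na2S2O3 wash
Reagents that add atoms: bromine, BrBr
Why: Twofold electrophilic aromatic bromination at the only two free positions of a very electron‑rich arene, each flanked by two methoxy groups; no stereocentre is formed.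

**Step 2**
Reactants: 2 1,4-dibromo-2,3,5,6-tetramethoxybenzene (3 equiv, excess recovered); 3 1-(5-methoxy-2-nitrophenyl)ethan-1-one; 4 4-methylbenzenesulfonohydrazide
Product: 6 1-bromo-2,3,5,6-tetramethoxy-4-[1-(5-methoxy-2-nitrophenyl)ethenyl]benzene, via tosylhydrazone 5 (not isolated)
Conditions: 3 + 4 (1.05 equiv), 1,4-dioxane, 80 °C, 2 h; then 2, Pd2(dba)3 (2.5 mol %), XPhos (10 mol %), LiOtBu (2.6 equiv), 100 °C
Reagents that add atoms: none
Why: Barluenga cross‑coupling, in which the tosylhydrazone formed in the flask acts as carbene source for the aryl–palladium bromide from 2, and aryl migration followed by β‑hydride elimination from the methyl group gives the 1,1‑diarylethene, the threefold excess of 2 holding the reaction at mono‑coupling; no stereocentre is formed.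

**Step 3**
Reactants: 6 1-bromo-2,3,5,6-tetramethoxy-4-[1-(5-methoxy-2-nitrophenyl)ethenyl]benzene; 7 1-(5-hydroxy-2-nitrophenyl)ethan-1-one (1.4 equiv); 4 4-methylbenzenesulfonohydrazide
Product: 9 4-nitro-3-(1-{2,3,5,6-tetramethoxy-4-[1-(5-methoxy-2-nitrophenyl)ethenyl]phenyl}ethenyl)phenol, via tosylhydrazone 8 (not isolated)
Conditions: 7 + 4 (1.45 equiv), 1,4-dioxane, 80 °C, 2 h; then 6, Pd2(dba)3 (4 mol %), XPhos (16 mol %), LiOtBu (5 equiv), 105 °C; aq. NH4Cl
Reagents that add atoms: none
Why: Second Barluenga cross‑coupling at the remaining hindered C–Br bond, with the nitrophenol carried as its lithium phenoxide (too weak a nucleophile for C–O coupling) and the nitro groups and first alkene inert to zerovalent palladium when no reductant is present; no stereocentre is formed.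

**Step 4**
Reactants: 9 4-nitro-3-(1-{2,3,5,6-tetramethoxy-4-[1-(5-methoxy-2-nitrophenyl)ethenyl]phenyl}ethenyl)phenol
Product: 10 3-[2,3,5,6-tetramethoxy-4-(5-methoxy-1H-indol-3-yl)phenyl]-1H-indol-5-ol (CNP0244913.0)
Conditions: Cp2TiCl2 (20 mol %), Mn dust (6 equiv), 2,4,6-collidine·HCl (10 equiv), THF, 25 to 45 °C, Ar; aq. citric acid work‑up
Reagents that add atoms: none
Why: Proposed new method: a titanocene‑catalysed twofold deoxygenative N‑annulation in which Cp2TiCl (trivalent titanium, generated from Cp2TiCl2 and Mn) binds each nitro group through oxygen and reduces it by inner‑sphere electron transfer to the nitroso level, the nitrosoarene closes onto the coplanar terminal alkene by 1,5‑electrocyclisation and hydrogen shift to the 1‑hydroxyindole level, a further titanium‑mediated N–O cleavage gives the N–H indole, and collidinium chloride protonates the Ti–O bonds so that Mn regenerates the catalyst while the low standing concentration of reductant disfavours over‑reduction to the aniline; the closest known reaction types are the stoichiometric aqueous TiCl3 reductive cyclisation of 2‑nitrostyrenes (a Cadogan–Sundberg‑type indole synthesis) and titanocene‑catalysed reductions turned over by Mn and collidinium chloride; both C–N bonds and both pyrrole rings are formed here and no stereocentre is formed.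

**Compound list**
1 | 1,2,4,5-tetramethoxybenzene | COc1cc(OC)c(OC)cc1OC | starting material
2 | 1,4-dibromo-2,3,5,6-tetramethoxybenzene | COc1c(Br)c(OC)c(OC)c(Br)c1OC | intermediate
3 | 1-(5-methoxy-2-nitrophenyl)ethan-1-one | CC(=O)c1cc(OC)ccc1[N+](=O)[O-] | starting material
4 | 4-methylbenzenesulfonohydrazide | Cc1ccc(cc1)S(=O)(=O)NN | starting material
5 | N'-[1-(5-methoxy-2-nitrophenyl)ethylidene]-4-methylbenzenesulfonohydrazide (C=N geometry not defined, irrelevant) | CC(=NNS(=O)(=O)c1ccc(C)cc1)c1cc(OC)ccc1[N+](=O)[O-] | intermediate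
6 | 1-bromo-2,3,5,6-tetramethoxy-4-[1-(5-methoxy-2-nitrophenyl)ethenyl]benzene | C=C(c1c(OC)c(OC)c(Br)c(OC)c1OC)c1cc(OC)ccc1[N+](=O)[O-] | intermediate
7 | 1-(5-hydroxy-2-nitrophenyl)ethan-1-one | CC(=O)c1cc(O)ccc1[N+](=O)[O-] | starting material
8 | N'-[1-(5-hydroxy-2-nitrophenyl)ethylidene]-4-methylbenzenesulfonohydrazide (C=N geometry not defined, irrelevant) | CC(=NNS(=O)(=O)c1ccc(C)cc1)c1cc(O)ccc1[N+](=O)[O-] | intermediate
9 | 4-nitro-3-(1-{2,3,5,6-tetramethoxy-4-[1-(5-methoxy-2-nitrophenyl)ethenyl]phenyl}ethenyl)phenol | C=C(c1c(OC)c(OC)c(C(=C)c2cc(O)ccc2[N+](=O)[O-])c(OC)c1OC)c1cc(OC)ccc1[N+](=O)[O-] | intermediate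
10 | 3-[2,3,5,6-tetramethoxy-4-(5-methoxy-1H-indol-3-yl)phenyl]-1H-indol-5-ol | COc1ccc2[nH]cc(-c3c(OC)c(OC)c(-c4c[nH]c5ccc(O)cc45)c(OC)c3OC)c2c1 | target

**Totals**
Total step count: 4. Longest linear sequence: 4 steps (1 → 2 → 6 → 9 → 10).

**Three steps most likely to fail**

Step 4, the proposed new annulation. The risks are over‑reduction of a nitroso group to the aniline before ring closure, stalling at the 1‑hydroxyindole level, and catalyst binding by the phenol. The fallback uses known chemistry, sets out from 9 and comes back at 10. It is the palladium‑catalysed reductive N‑heterocyclisation with carbon monoxide: Pd(OAc)2 (10 mol %), 1,10‑phenanthroline (20 mol %), CO (6 atm), DMF, 100 °C. This is the established second half of the carbene‑coupling/reductive‑cyclisation indole synthesis for α‑aryl‑2‑nitrostyrenes. It replaces one‑electron early‑metal reduction in solution by two‑electron oxygen‑atom transfer to CO at palladium in an autoclave. The fallback makes no new compound (F0).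

Step 2. The risks are slow oxidative addition and carbene insertion at a bromide flanked by two methoxy groups, and loss of mono‑selectivity on the symmetric dibromide. The fallback sets out from 2 and comes back at 6, with the coupling polarity reversed and the desymmetrisation done by halogen–metal exchange. Treatment of 2 with n‑BuLi (1.0 equiv, THF, −78 °C) gives cleanly the mono‑exchanged (4-bromo-2,3,5,6-tetramethoxyphenyl)lithium F1. Quenching with N‑methoxy‑N‑methylacetamide gives 1-(4-bromo-2,3,5,6-tetramethoxyphenyl)ethan-1-one F2. Condensation with 4 (MeOH, cat. HCl, 65 °C) gives N'-[1-(4-bromo-2,3,5,6-tetramethoxyphenyl)ethylidene]-4-methylbenzenesulfonohydrazide F3. Barluenga coupling of F3 with commercial 2‑bromo‑4‑methoxy‑1‑nitrobenzene (Pd2(dba)3, XPhos, LiOtBu, 1,4‑dioxane, 90 °C) then gives 6. The activated, unhindered bromonitroarene undergoes oxidative addition far faster than the hindered, electron‑rich C–Br bond of F3.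

Step 3. The risk is the unprotected nitrophenol: poor solubility of the dilithiated hydrazone and catalyst inhibition by phenoxide. The fallback sets out from 7, with 6 as coupling partner, and comes back at 10; the phenol is carried as a benzyl ether and released last.
- O‑Benzylation of 7 (BnBr, K2CO3, DMF, rt) gives 1-[5-(benzyloxy)-2-nitrophenyl]ethan-1-one F4.
- Condensation with 4 gives N'-{1-[5-(benzyloxy)-2-nitrophenyl]ethylidene}-4-methylbenzenesulfonohydrazide F5.
- Coupling of F5 with 6 under the step 3 conditions (2.6 equiv LiOtBu) gives 1-{1-[5-(benzyloxy)-2-nitrophenyl]ethenyl}-2,3,5,6-tetramethoxy-4-[1-(5-methoxy-2-nitrophenyl)ethenyl]benzene F6.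
- Twofold ring closure with Pd(OAc)2, 1,10‑phenanthroline and CO gives 5-(benzyloxy)-3-[2,3,5,6-tetramethoxy-4-(5-methoxy-1H-indol-3-yl)phenyl]-1H-indole F7.
- Hydrogenolysis (H2, 1 atm, Pd/C, EtOAc–MeOH, rt) gives 10.

**Further compounds**
F1 | step 2 | (4-bromo-2,3,5,6-tetramethoxyphenyl)lithium | [Li]c1c(OC)c(OC)c(Br)c(OC)c1OC
F2 | step 2 | 1-(4-bromo-2,3,5,6-tetramethoxyphenyl)ethan-1-one | CC(=O)c1c(OC)c(OC)c(Br)c(OC)c1OC
F3 | step 2 | N'-[1-(4-bromo-2,3,5,6-tetramethoxyphenyl)ethylidene]-4-methylbenzenesulfonohydrazide | CC(=NNS(=O)(=O)c1ccc(C)cc1)c1c(OC)c(OC)c(Br)c(OC)c1OC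
F4 | step 3 | 1-[5-(benzyloxy)-2-nitrophenyl]ethan-1-one | CC(=O)c1cc(OCc2ccccc2)ccc1[N+](=O)[O-]
F5 | step 3 | N'-{1-[5-(benzyloxy)-2-nitrophenyl]ethylidene}-4-methylbenzenesulfonohydrazide | CC(=NNS(=O)(=O)c1ccc(C)cc1)c1cc(OCc2ccccc2)ccc1[N+](=O)[O-]
F6 | step 3 | 1-{1-[5-(benzyloxy)-2-nitrophenyl]ethenyl}-2,3,5,6-tetramethoxy-4-[1-(5-methoxy-2-nitrophenyl)ethenyl]benzene | C=C(c1c(OC)c(OC)c(C(=C)c2cc(OCc3ccccc3)ccc2[N+](=O)[O-])c(OC)c1OC)c1cc(OC)ccc1[N+](=O)[O-]
F7 | step 3 | 5-(benzyloxy)-3-[2,3,5,6-tetramethoxy-4-(5-methoxy-1H-indol-3-yl)phenyl]-1H-indole | COc1ccc2[nH]cc(-c3c(OC)c(OC)c(-c4c[nH]c5ccc(OCc6ccccc6)cc45)c(OC)c3OC)c2c1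
F0 | step 4 | none | none
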